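## Structural features

The target is a C2-symmetric bis-isoflavan: two chromane units (ring A with 7-OH, fused to pyran ring C made of O1, C2H2, C3H and C4H2) each carry a benzene ring B at C3, and the two rings B are linked para to C3 through one diaryl ether oxygen (C4′–O–C4″). Each ring B is contiguously tetrasubstituted (C1′ chromane, C2′ OMe, C3′ OH, C4′ ether oxygen), so the centre is a 2,2′-dihydroxy diaryl ether in which both ortho positions of each hydroxyl are occupied. The only stereocentres are the two C3 atoms, both R; they are ten bonds apart and cannot relay configuration to one another, so the C2 isomer must be won over the meso isomer by independent control at each end. Each C3 is a tertiary benzylic carbon flanked by two methylene groups; it is stable in the target but epimerizable in any intermediate in which C2 or C4 is a carbonyl carbon. The fragile groups are the four free phenols, above all the 3′-hydroxyls on the very electron-rich rings B, which oxidise easily and are best unmasked last. The real difficulty is to set two remote, unfunctionalised stereocentres with the same sense while building two pyran rings, and to make the hindered, doubly ortho-oxygenated diaryl ether with its OMe/OH pattern. The key step exploits two facts: in each half O1–C8a–C4a–C4 is a masked o-quinone methide and C3–C2 are the α-carbon and carboxyl carbon of an arylacetic acid of ring B, and the C2 axis through the ether oxygen makes the halves identical, so a two-fold [4+2] union of one central bis(arylacetic acid) with two o-quinone methides closes both rings C and sets both stereocentres at once.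

## Logic of the disconnections

**19 ⇒ 18.** Cut: the four O–CH2Ph bonds (O7 on each ring A, O3′ on each ring B). Reason: one kind of protecting group on all four phenols lets a single hydrogenolysis end the route and keeps the oxidation-prone rings B masked until the last flask. Gain: none in skeleton, but every earlier step works on a non-acidic, non-oxidisable substrate. Demand: 18 must contain no other reducible or epimerizable site, which holds.

**18 ⇒ 17.** Cut: the two O1–C2 ether bonds. Reason: opening ring C at O1–C2 gives a ring-A phenol and a primary alcohol, which is the reduced form of a lactone. Gain: the cyclic ether is traced to the oxidation level that the key step delivers. Demand: a two-fold intramolecular etherification in which only the ring-A phenols are free and C3 is not a reacting centre.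

**17 ⇒ 16.** Change: C2 from CH2OH (with O1–H) back to the lactone C(=O)–O1 at both ends; no skeletal bond is cut. Reason: a lactone carbonyl at C2 is what makes the α-carbon C3 nucleophilic in the key step. Demand: hydride reduction must be faster than enolisation at C3, which is α-aryl and α-acyl in 16.

**16 ⇒ 9 + two 13 (through 14 and 15).** Cut: C3–C4 and O1–C2 at both ends, four bonds in all, which opens both rings C and removes both stereocentres. In one sentence: a two-fold, carbene-catalysed formal [4+2] annulation of 9 with two molecules of 15 closes both rings C and sets both C3 centres. This sentence does not describe the obvious route, which makes a monomer by isoflavone chemistry and joins two of them through the ether. Gain: 16 falls to one achiral, symmetric core (9) and one small achiral ring-A piece (13). Demand: catalyst control of the enolate face twice over, slow release of 15 so that trapping outruns its oligomerisation, and a product that does not enolise under the conditions.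

**13 ⇒ 12 ⇒ 11 ⇒ 10.** Cut: the O–acetyl bond, then the benzylic C–H (aldehyde reduction), then the O–Si bond. Reason: 13 holds a fluoride-labile trigger on O1 and a leaving group on C4; the acetate is chosen because a benzylic halide para to an alkoxy group would ionise on storage. Demand: no O-to-O silyl migration during the reduction.

**9 ⇒ 8 ⇒ 7.** Cut: the two C1′–CH2 bonds (after ester cleavage). Reason: an aryl bromide is an inert placeholder for the acetic acid side chain during the base- and oxidant-mediated steps that build the core. Gain: the side chain arrives in one two-fold cross-coupling. Demand: coupling of an ester enolate equivalent with an electron-rich, ortho-methoxy aryl bromide, twice.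

**7 ⇒ 6 ⇒ 4 (through 5).** Cut: the two O3′–benzyl bonds, then the C3′–O bonds, which are traced to C3′–CHO by oxygen insertion into the aryl–formyl bond. Reason: the formyl group first activates the ether-forming substitution and then becomes the C3′ oxygen, so the OMe/OH/OAr pattern arises without any differentiation of phenols. Demand: aryl migration, not hydride migration, in the peracid step; two flanking oxygen donors secure it.

**4 ⇒ two 2 (through 3).** Cut: both C4′–O bonds of the diaryl ether; one oxygen atom from water joins two molecules of 2. Reason: the fluoride in 2 is ortho to the formyl group and is displaced first by hydroxide and then by the resulting phenoxide 3. Gain: the symmetric core comes from a single monomer in one operation. Demand: hydroxide must attack the C–F carbon and not the formyl group; the stoichiometry corrects itself because each 3 consumes one 2.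

**2 ⇒ 1.** Cut: the aryl–CHO bond. Reason: the C–H between F and OMe in 1 is the most acidic site, so directed lithiation and formylation place the formyl group exactly between the two groups that need it.

## Other disconnections considered

**Alternative 1:** the one that comes to mind first. Cut: one C4′–O bond of the central diaryl ether. Forward key step: Ullmann-type etherification (CuI, copper monoiodide, monovalent copper, with an N,O-ligand and K3PO4) of phenol A1 with aryl bromide A2, each an enantiopure isoflavan made by its own asymmetric sequence. Ground for preferring the chosen plan: the coupling would join two very electron-rich partners at positions each flanked by an ortho benzyloxy group, which is the least favourable case for copper-mediated C–O coupling. It also needs two different monomers, so the stereocentre must be made twice in separate sequences and the C2 symmetry is never used. The chosen plan forms the ether on a small fluoroaldehyde and sets both centres in one flask.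

**Alternative 2:** Cut: the two C3–C4 bonds as carbene C–H insertions. Forward key step: the bis(aryldiazoacetate) A3 and the toluene derivative A4 with a chiral dirhodium tetracarboxylate such as Rh2(S-DOSP)4 would give the bis(2,3-diarylpropanoate) A5 by two-fold insertion into the methyl C–H bonds of A4. Ground for preferring the chosen plan: the carbene would have to choose a primary benzylic C–H ortho to an ether over the OCH2Ph hydrogens, which are among the most activated C–H bonds for such carbenes, and over the unsubstituted C5–C6 edge of the electron-rich ring (cyclopropanation or aromatic substitution). The ortho methoxy group on the carbene aryl is also expected to erode face selectivity, and the step closes no ring. The chosen step has one reactive site on each partner and closes ring C as it sets C3.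

**Alternative 3:** Cut: the two C3–C1′ bonds by a biomimetic 1,2-aryl shift. Forward key step: two-fold oxidative rearrangement of the bis(2′-hydroxychalcone) A6 with Tl(NO3)3 (thallium trinitrate, trivalent thallium) in methanol, then acid, to the bis-isoflavone A7; the stereocentres would follow by asymmetric reduction of the flat C2=C3–C4=O unit and removal of the C4 oxygen. Ground for preferring the chosen plan: the key step makes no stereocentre, so stereocontrol is postponed to a reduction that places a carbonyl or carbinol next to C3 and then requires a benzylic deoxygenation at both ends. That adds redox steps, and the strong oxidant meets the tetra-oxygenated ring B. The chosen plan reaches the right oxidation pattern directly and sets configuration in the C–C bond-forming event.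

Key step: step 10

Assumptions:
- The sense of induction of the aminoindanol-derived triazolium salt is taken to be that the (5aR,10bS) salt gives (R) at C3; should the opposite hold, the equally available antipodal salt is used.
- Compounds 1 and 10, the zinc reagent of step 5 (as a THF solution) and the triazolium salt are taken as purchasable.
- Ring B is numbered C1′ (bonded to C3) to C6′; the second half is identical by symmetry.

## Steps

Step 1
Reactants: 1 1-bromo-4-fluoro-2-methoxybenzene
Product: 2 3-bromo-6-fluoro-2-methoxybenzaldehyde
Conditions: LDA (1.1 equiv), THF, −78 °C; DMF, −78 → −20 °C; AcOH quench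
Reagents that add atoms: N,N-dimethylformamide, CN(C)C=O
Why: Directed ortho-lithiation and formylation: the C–H between F and OMe is the most acidic site, LDA does not exchange the bromide, and the aryllithium is held at −78 °C to prevent loss of LiF to an aryne.

Step 2
Reactants: 2 3-bromo-6-fluoro-2-methoxybenzaldehyde (two molecules)
Product: 4 6,6'-oxybis(3-bromo-2-methoxybenzaldehyde), via 3-bromo-6-hydroxy-2-methoxybenzaldehyde cesium salt 3 (not isolated)
Conditions: Cs2CO3 (1.05 equiv), H2O (0.5 equiv), DMSO, 60 °C then 110 °C
Reagents that add atoms: water, O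
Why: Two consecutive nucleophilic aromatic substitutions (SNAr) activated by the ortho formyl group: hydroxide from carbonate and water displaces fluoride to give phenoxide 3, which displaces fluoride from a second molecule of 2. The bromide is meta to the formyl group and is not activated, and the stoichiometry corrects itself because each 3 consumes one 2.

Step 3
Reactants: 4 6,6'-oxybis(3-bromo-2-methoxybenzaldehyde)
Product: 6 6,6'-oxybis(3-bromo-2-methoxyphenol), via bis(aryl formate) 5 (not isolated)
Conditions: mCPBA (2.6 equiv), CH2Cl2, 0 °C → rt; aq. Na2S2O3/NaHCO3 wash; K2CO3 (cat.), MeOH, rt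
Reagents that add atoms: 3-chloroperoxybenzoic acid, OOC(=O)c1cccc(Cl)c1
Why: Baeyer–Villiger (Dakin-type) oxidation: the ring carbon bearing CHO has two ortho oxygen donors, so the aryl group migrates in the Criegee intermediate to give formate 5, and methanolysis frees the phenol. The aryl bromides and the diaryl ether are inert to peracid.

Step 4
Reactants: 6 6,6'-oxybis(3-bromo-2-methoxyphenol)
Product: 7 1,1'-oxybis[2-(benzyloxy)-4-bromo-3-methoxybenzene]
Conditions: BnBr (2.4 equiv), K2CO3, DMF, 50 °C
Reagents that add atoms: benzyl bromide, BrCc1ccccc1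
Why: Williamson etherification of the two hindered phenols. Benzyl masks the acidic, oxidation-prone O3′ through the enolate, hydride and Mitsunobu steps and leaves at the end together with the ring-A benzyl groups.

Step 5
Reactants: 7 1,1'-oxybis[2-(benzyloxy)-4-bromo-3-methoxybenzene]
Product: 8 di-tert-butyl 2,2'-{oxybis[3-(benzyloxy)-2-methoxy-4,1-phenylene]}diacetate
Conditions: BrZnCH2CO2t-Bu (3 equiv, THF solution), Pd2(dba)3 (2.5 mol %), XPhos (10 mol %), THF, 65 °C
Reagents that add atoms: (2-tert-butoxy-2-oxoethyl)zinc bromide, CC(C)(C)OC(=O)C[Zn]Br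
Why: Palladium-catalysed coupling of a zinc ester enolate (Reformatsky reagent) with an aryl bromide, a Negishi-type α-arylation under neutral conditions. The bulky biarylphosphine speeds oxidative addition to the electron-rich, ortho-methoxy bromide, and no base-sensitive group is present.

Step 6
Reactants: 8 di-tert-butyl 2,2'-{oxybis[3-(benzyloxy)-2-methoxy-4,1-phenylene]}diacetate
Product: 9 2,2'-{oxybis[3-(benzyloxy)-2-methoxy-4,1-phenylene]}diacetic acid
Conditions: CF3CO2H/CH2Cl2 (1:3), 0 °C → rt
Reagents that add atoms: none
Why: Acidolysis of the tert-butyl esters with loss of isobutene (E1). Benzyl aryl ethers and the diaryl ether should survive short exposure to dilute acid at or below room temperature.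

Step 7
Reactants: 10 4-(benzyloxy)-2-hydroxybenzaldehyde
Product: 11 4-(benzyloxy)-2-[(tert-butyldimethylsilyl)oxy]benzaldehyde
Conditions: t-BuMe2SiCl, imidazole, CH2Cl2, rt
Reagents that add atoms: tert-butyldimethylsilyl chloride, CC(C)(C)[Si](C)(C)Cl
Why: Silylation of the phenol; the aryl silyl ether is the fluoride-sensitive trigger for the later release of the o-quinone methide.

Step 8
Reactants: 11 4-(benzyloxy)-2-[(tert-butyldimethylsilyl)oxy]benzaldehyde
Product: 12 {4-(benzyloxy)-2-[(tert-butyldimethylsilyl)oxy]phenyl}methanol
Conditions: NaBH4, EtOH/THF, −10 °C; pH 7 buffer quench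
Reagents that add atoms: none
Why: Borohydride reduction of the aldehyde; the low temperature and neutral quench keep the silyl group from migrating from the phenolic oxygen to the new benzylic alkoxide.

Step 9
Reactants: 12 {4-(benzyloxy)-2-[(tert-butyldimethylsilyl)oxy]phenyl}methanol
Product: 13 4-(benzyloxy)-2-[(tert-butyldimethylsilyl)oxy]benzyl acetate
Conditions: Ac2O, pyridine, DMAP (cat.), CH2Cl2, 0 °C
Reagents that add atoms: acetic anhydride, CC(=O)OC(C)=O
Why: Acylation of the primary alcohol. Acetate is chosen as the leaving group because a benzylic halide para to an alkoxy group would ionise on storage, whereas the acetate is stable until the phenoxide is unmasked.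

Step 10
Reactants: 9 2,2'-{oxybis[3-(benzyloxy)-2-methoxy-4,1-phenylene]}diacetic acid; 13 4-(benzyloxy)-2-[(tert-butyldimethylsilyl)oxy]benzyl acetate (2.6 equiv)
Product: 16 (3R,3'R)-3,3'-{oxybis[3-(benzyloxy)-2-methoxy-4,1-phenylene]}bis[7-(benzyloxy)chroman-2-one], via bis(acyl imidazole) 14 (not isolated), via o-quinone methide 15 (not isolated)
Conditions: CDI (2.1 equiv), THF, rt; then 13, (5aR,10bS)-2-mesityl-5a,10b-dihydro-4H,6H-indeno[2,1-b][1,2,4]triazolo[4,3-d][1,4]oxazin-2-ium tetrafluoroborate (20 mol %), CsF (3 equiv), 18-crown-6 (20 mol %), 4 Å MS, THF, −10 °C → rt; AcOH quench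
Reagents that add atoms: none
Why: Formal [4+2] annulation under N-heterocyclic carbene catalysis with dual Lewis-base activation; the closest known reaction type is the carbene-catalysed union of acyl imidazoles with fluoride-released o-quinone methides to give 3-substituted 3,4-dihydrocoumarins. CDI turns both carboxyl groups into acyl imidazoles (14); the triazolylidene adds to each acyl group and the acidic α-aryl C–H of the acyl azolium is removed to give a Z azolium enolate, while fluoride desilylates 13 and the phenoxide expels acetate, helped by the para benzyloxy group, so that 15 is fed in slowly. The enolate carbon adds to the exocyclic CH2 of 15 (C3–C4 bond, driven by re-aromatisation of ring A) and the phenoxide so formed acylates on the acyl azolium (O1–C2 bond), which releases the carbene. Each ring C thus closes by Michael addition followed by 6-exo-trig lactonisation, or in the concerted limit as an inverse-demand hetero-Diels–Alder addition of the oxadiene O=C–C=CH2 to the enolate C=C. C3 and C3′ are set in the C–C bond-forming event by the catalyst alone: the indane backbone shields one face of the Z enolate, and because the two ends are ten bonds apart they react independently with the same sense. A minor-sense event at one end leads mainly to the meso diastereomer and not to the enantiomer, so the enantiomeric purity of the C2-symmetric product should exceed that of a single annulation, and the meso isomer is removed as a diastereomer. The step needs C- over O-alkylation and attack at CH2 only, both secured by the polarity of 15, and it needs the product not to enolise: the ortho methoxy group twists ring B out of the enolate plane and lowers the kinetic acidity of C3–H, and the mixture is kept cold and quenched with AcOH.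

Step 11
Reactants: 16 (3R,3'R)-3,3'-{oxybis[3-(benzyloxy)-2-methoxy-4,1-phenylene]}bis[7-(benzyloxy)chroman-2-one]
Product: 17 (2R,2'R)-2,2'-{oxybis[3-(benzyloxy)-2-methoxy-4,1-phenylene]}bis{3-[4-(benzyloxy)-2-hydroxyphenyl]propan-1-ol}
Conditions: LiBH4 (4 equiv), THF, −20 → 0 °C; aq. NH4Cl
Reagents that add atoms: none
Why: Hydride reduction of the aryl-ester lactones to primary alcohol and phenol. The very electrophilic lactone carbonyl should be reduced faster than C3–H is removed, and the α-aryl aldehyde set free from the hemiacetal is reduced at once, as in the reductive removal of auxiliaries from α-aryl imides, so C3 keeps its configuration.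

Step 12
Reactants: 17 (2R,2'R)-2,2'-{oxybis[3-(benzyloxy)-2-methoxy-4,1-phenylene]}bis{3-[4-(benzyloxy)-2-hydroxyphenyl]propan-1-ol}
Product: 18 (3R,3'R)-3,3'-{oxybis[3-(benzyloxy)-2-methoxy-4,1-phenylene]}bis[7-(benzyloxy)chromane]
Conditions: PPh3, DIAD, THF (0.01 M), 0 °C → rt
Reagents that add atoms: none
Why: Two-fold intramolecular Mitsunobu etherification: the ring-A phenol, the only acidic OH present, displaces the activated primary oxygen in a 6-exo-tet SN2 closure. C3 is not a reacting centre, and high dilution disfavours intermolecular ether formation.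

Step 13
Reactants: 18 (3R,3'R)-3,3'-{oxybis[3-(benzyloxy)-2-methoxy-4,1-phenylene]}bis[7-(benzyloxy)chromane]
Product: 19 (3R,3'R)-3,3'-[oxybis(3-hydroxy-2-methoxy-4,1-phenylene)]bis(chroman-7-ol)
Conditions: H2 (1 atm), 10% Pd/C, EtOAc/MeOH, rt; handled under argon
Reagents that add atoms: none
Why: Hydrogenolysis of four benzyl aryl ethers over palladium. The O1–C2 bond is an alkyl aryl ether and not benzylic, and no reducible or epimerizable site remains, so both (R) centres and the diaryl ether should survive.

## Compound list

1 | 1-bromo-4-fluoro-2-methoxybenzene | COc1cc(F)ccc1Br | starting material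
2 | 3-bromo-6-fluoro-2-methoxybenzaldehyde | COc1c(Br)ccc(F)c1C=O | intermediate
3 | 3-bromo-6-hydroxy-2-methoxybenzaldehyde (present as its cesium phenoxide) | COc1c(Br)ccc(O)c1C=O | intermediate (not isolated)
4 | 6,6'-oxybis(3-bromo-2-methoxybenzaldehyde) | COc1c(Br)ccc(Oc2ccc(Br)c(OC)c2C=O)c1C=O | intermediate
5 | 6,6'-oxybis(3-bromo-2-methoxyphenyl) diformate | COc1c(Br)ccc(Oc2ccc(Br)c(OC)c2OC=O)c1OC=O | intermediate (not isolated)
6 | 6,6'-oxybis(3-bromo-2-methoxyphenol) | COc1c(Br)ccc(Oc2ccc(Br)c(OC)c2O)c1O | intermediate
7 | 1,1'-oxybis[2-(benzyloxy)-4-bromo-3-methoxybenzene] | COc1c(Br)ccc(Oc2ccc(Br)c(OC)c2OCc2ccccc2)c1OCc1ccccc1 | intermediate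
8 | di-tert-butyl 2,2'-{oxybis[3-(benzyloxy)-2-methoxy-4,1-phenylene]}diacetate | COc1c(CC(=O)OC(C)(C)C)ccc(Oc2ccc(CC(=O)OC(C)(C)C)c(OC)c2OCc2ccccc2)c1OCc1ccccc1 | intermediate
9 | 2,2'-{oxybis[3-(benzyloxy)-2-methoxy-4,1-phenylene]}diacetic acid | COc1c(CC(=O)O)ccc(Oc2ccc(CC(=O)O)c(OC)c2OCc2ccccc2)c1OCc1ccccc1 | intermediate
10 | 4-(benzyloxy)-2-hydroxybenzaldehyde | O=Cc1ccc(OCc2ccccc2)cc1O | starting material
11 | 4-(benzyloxy)-2-[(tert-butyldimethylsilyl)oxy]benzaldehyde | O=Cc1ccc(OCc2ccccc2)cc1O[Si](C)(C)C(C)(C)C | intermediate
12 | {4-(benzyloxy)-2-[(tert-butyldimethylsilyl)oxy]phenyl}methanol | OCc1ccc(OCc2ccccc2)cc1O[Si](C)(C)C(C)(C)C | intermediate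
13 | 4-(benzyloxy)-2-[(tert-butyldimethylsilyl)oxy]benzyl acetate | CC(=O)OCc1ccc(OCc2ccccc2)cc1O[Si](C)(C)C(C)(C)C | intermediate
14 | 2,2'-{oxybis[3-(benzyloxy)-2-methoxy-4,1-phenylene]}bis[1-(1H-imidazol-1-yl)ethan-1-one] | COc1c(CC(=O)n2ccnc2)ccc(Oc2ccc(CC(=O)n3ccnc3)c(OC)c2OCc2ccccc2)c1OCc1ccccc1 | intermediate (not isolated)
15 | 3-(benzyloxy)-6-methylidenecyclohexa-2,4-dien-1-one | C=C1C=CC(OCc2ccccc2)=CC1=O | intermediate (not isolated)
16 | (3R,3'R)-3,3'-{oxybis[3-(benzyloxy)-2-methoxy-4,1-phenylene]}bis[7-(benzyloxy)chroman-2-one] | COc1c([C@@H]2C(=O)Oc3cc(OCc4ccccc4)ccc3C2)ccc(Oc2ccc([C@@H]3C(=O)Oc4cc(OCc5ccccc5)ccc4C3)c(OC)c2OCc2ccccc2)c1OCc1ccccc1 | intermediate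
17 | (2R,2'R)-2,2'-{oxybis[3-(benzyloxy)-2-methoxy-4,1-phenylene]}bis{3-[4-(benzyloxy)-2-hydroxyphenyl]propan-1-ol} | COc1c([C@@H](Cc2ccc(OCc3ccccc3)cc2O)CO)ccc(Oc2ccc([C@@H](Cc3ccc(OCc4ccccc4)cc3O)CO)c(OC)c2OCc2ccccc2)c1OCc1ccccc1 | intermediate
18 | (3R,3'R)-3,3'-{oxybis[3-(benzyloxy)-2-methoxy-4,1-phenylene]}bis[7-(benzyloxy)chromane] | COc1c([C@@H]2COc3cc(OCc4ccccc4)ccc3C2)ccc(Oc2ccc([C@@H]3COc4cc(OCc5ccccc5)ccc4C3)c(OC)c2OCc2ccccc2)c1OCc1ccccc1 | intermediate
19 | (3R,3'R)-3,3'-[oxybis(3-hydroxy-2-methoxy-4,1-phenylene)]bis(chroman-7-ol) | COc1c([C@@H]2COc3cc(O)ccc3C2)ccc(Oc2ccc([C@@H]3COc4cc(O)ccc4C3)c(OC)c2O)c1O | target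

## Step count and least certain steps

Total: 13 steps. Longest linear sequence: 10 steps (steps 1–6 and 10–13); the ring-A piece takes 3 steps (7–9) and joins at step 10.

**Step 10 (key step).** Most likely to go wrong: loss of enantiopurity, either by enolisation of the α-aryl lactone in the fluoride/imidazole medium or by an uncatalysed background alkylation of the enolised acyl imidazole. Oligomerisation of the o-quinone methide could also outrun the second annulation and leave the reaction at the mono-annulated stage. In addition, the meso isomer has remote centres and may be hard to separate.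

Fallback (sets out from 9, returns at 17): the stereocentres are set by auxiliary-controlled alkylation instead of catalysis. Diacid 9 is converted through its mixed pivalic anhydride (t-BuCOCl, Et3N, THF, −20 °C) with lithiated (R)-4-benzyl-1,3-oxazolidin-2-one into the bis-imide (4R,4'R)-3,3'-(2,2'-{oxybis[3-(benzyloxy)-2-methoxy-4,1-phenylene]}diacetyl)bis(4-benzyl-1,3-oxazolidin-2-one) F1. Alcohol 12 is turned into [5-(benzyloxy)-2-(bromomethyl)phenoxy](tert-butyl)dimethylsilane F2 (PPh3, CBr4, CH2Cl2, 0 °C, used at once). Two-fold alkylation of the sodium Z enolate of F1 (NaN(SiMe3)2, THF, −78 °C) with F2, anti to the benzyl group of each auxiliary, should give the bis-alkylated imide (4R,4'R)-3,3'-[(2R,2'R)-2,2'-{oxybis[3-(benzyloxy)-2-methoxy-4,1-phenylene]}bis(3-{4-(benzyloxy)-2-[(tert-butyldimethylsilyl)oxy]phenyl}propanoyl)]bis(4-benzyl-1,3-oxazolidin-2-one) F3. LiBH4 (THF, 0 °C) removes both auxiliaries to give the bis(silyl ether) diol (2R,2'R)-2,2'-{oxybis[3-(benzyloxy)-2-methoxy-4,1-phenylene]}bis(3-{4-(benzyloxy)-2-[(tert-butyldimethylsilyl)oxy]phenyl}propan-1-ol) F4, and Bu4NF (THF, 0 °C) frees the ring-A phenols to give 17.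

**Step 2.** Most likely to go wrong: attack of hydroxide at the formyl group (Cannizzaro-type disproportionation) in the polar aprotic medium, or stalling at the phenoxide stage because the ortho-formyl phenoxide is a weak nucleophile.

Fallback (sets out from 2, returns at 4): the oxygen is brought in by a hydroxide surrogate and the two substitutions are separated. One portion of 2 is treated with 2-(methylsulfonyl)ethanol and NaH in DMF (0 °C → rt) to give 3-bromo-2-methoxy-6-[2-(methylsulfonyl)ethoxy]benzaldehyde F5, which loses (methylsulfonyl)ethene by E1cB elimination under the same conditions and gives phenol 3 after acidic work-up. Isolated 3 is then coupled with a second portion of 2 (K2CO3, N,N-dimethylacetamide, 120 °C) to give 4 with no hydroxide present.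

**Step 5.** Most likely to go wrong: slow oxidative addition and competing protodehalogenation on the electron-rich, ortho-alkoxy dibromide, so that the coupling stops after one arm.

Fallback (sets out from 7, returns at 9): carbon is introduced through an aryllithium instead of a palladium cycle. Two-fold bromine–lithium exchange (n-BuLi, THF, −78 °C) and opening of oxirane in the presence of BF3·OEt2 should give 2,2'-{oxybis[3-(benzyloxy)-2-methoxy-4,1-phenylene]}di(ethan-1-ol) F6. Oxidation of both primary alcohols (TEMPO cat., PhI(OAc)2, MeCN/H2O) then gives 9 directly, which also removes step 6.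

**Step 11.** Most likely to go wrong: partial loss of configuration at C3 through enolisation of the lactone or of the transient α-aryl aldehyde before the second hydride is delivered.

Fallback (sets out from 16, returns at 18): C2 is kept at a tetrahedral oxidation level so that no free α-aryl aldehyde and no alkoxide base is present. i-Bu2AlH (CH2Cl2, −78 °C) stops at the bis-lactol (3R,3'R)-3,3'-{oxybis[3-(benzyloxy)-2-methoxy-4,1-phenylene]}bis[7-(benzyloxy)chroman-2-ol] F7. Ionic hydrogenation (Et3SiH, BF3·OEt2, CH2Cl2, −78 → −40 °C) removes the anomeric hydroxyl through the oxocarbenium ion and gives 18, bypassing 17 and step 12.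

## Further compounds

F1 | step 10 | (4R,4'R)-3,3'-(2,2'-{oxybis[3-(benzyloxy)-2-methoxy-4,1-phenylene]}diacetyl)bis(4-benzyl-1,3-oxazolidin-2-one) | COc1c(CC(=O)N2[C@H](Cc3ccccc3)COC2=O)ccc(Oc2ccc(CC(=O)N3[C@H](Cc4ccccc4)COC3=O)c(OC)c2OCc2ccccc2)c1OCc1ccccc1
F2 | step 10 | [5-(benzyloxy)-2-(bromomethyl)phenoxy](tert-butyl)dimethylsilane | BrCc1ccc(OCc2ccccc2)cc1O[Si](C)(C)C(C)(C)C
F3 | step 10 | (4R,4'R)-3,3'-[(2R,2'R)-2,2'-{oxybis[3-(benzyloxy)-2-methoxy-4,1-phenylene]}bis(3-{4-(benzyloxy)-2-[(tert-butyldimethylsilyl)oxy]phenyl}propanoyl)]bis(4-benzyl-1,3-oxazolidin-2-one) | COc1c([C@@H](Cc2ccc(OCc3ccccc3)cc2O[Si](C)(C)C(C)(C)C)C(=O)N2[C@H](Cc3ccccc3)COC2=O)ccc(Oc2ccc([C@@H](Cc3ccc(OCc4ccccc4)cc3O[Si](C)(C)C(C)(C)C)C(=O)N3[C@H](Cc4ccccc4)COC3=O)c(OC)c2OCc2ccccc2)c1OCc1ccccc1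
F4 | step 10 | (2R,2'R)-2,2'-{oxybis[3-(benzyloxy)-2-methoxy-4,1-phenylene]}bis(3-{4-(benzyloxy)-2-[(tert-butyldimethylsilyl)oxy]phenyl}propan-1-ol) | COc1c([C@@H](Cc2ccc(OCc3ccccc3)cc2O[Si](C)(C)C(C)(C)C)CO)ccc(Oc2ccc([C@@H](Cc3ccc(OCc4ccccc4)cc3O[Si](C)(C)C(C)(C)C)CO)c(OC)c2OCc2ccccc2)c1OCc1ccccc1
F5 | step 2 | 3-bromo-2-methoxy-6-[2-(methylsulfonyl)ethoxy]benzaldehyde | COc1c(Br)ccc(OCCS(C)(=O)=O)c1C=O
F6 | step 5 | 2,2'-{oxybis[3-(benzyloxy)-2-methoxy-4,1-phenylene]}di(ethan-1-ol) | COc1c(CCO)ccc(Oc2ccc(CCO)c(OC)c2OCc2ccccc2)c1OCc1ccccc1
F7 | step 11 | (3R,3'R)-3,3'-{oxybis[3-(benzyloxy)-2-methoxy-4,1-phenylene]}bis[7-(benzyloxy)chroman-2-ol] | COc1c([C@@H]2C(O)Oc3cc(OCc4ccccc4)ccc3C2)ccc(Oc2ccc([C@@H]3C(O)Oc4cc(OCc5ccccc5)ccc4C3)c(OC)c2OCc2ccccc2)c1OCc1ccccc1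
A1 | alternative 1 | (3R)-7-(benzyloxy)-3-[3-(benzyloxy)-4-hydroxy-2-methoxyphenyl]chromane | COc1c([C@@H]2COc3cc(OCc4ccccc4)ccc3C2)ccc(O)c1OCc1ccccc1
A2 | alternative 1 | (3R)-7-(benzyloxy)-3-[3-(benzyloxy)-4-bromo-2-methoxyphenyl]chromane | COc1c([C@@H]2COc3cc(OCc4ccccc4)ccc3C2)ccc(Br)c1OCc1ccccc1
A3 | alternative 2 | dimethyl 2,2'-{oxybis[3-(benzyloxy)-2-methoxy-4,1-phenylene]}bis(2-diazoacetate) | COc1c(C(=[N+]=[N-])C(=O)OC)ccc(Oc2ccc(C(=[N+]=[N-])C(=O)OC)c(OC)c2OCc2ccccc2)c1OCc1ccccc1
A4 | alternative 2 | 2,4-bis(benzyloxy)-1-methylbenzene | Cc1ccc(OCc2ccccc2)cc1OCc1ccccc1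
A5 | alternative 2 | dimethyl (2R,2'R)-2,2'-{oxybis[3-(benzyloxy)-2-methoxy-4,1-phenylene]}bis{3-[2,4-bis(benzyloxy)phenyl]propanoate} | COc1c([C@@H](Cc2ccc(OCc3ccccc3)cc2OCc2ccccc2)C(=O)OC)ccc(Oc2ccc([C@@H](Cc3ccc(OCc4ccccc4)cc3OCc3ccccc3)C(=O)OC)c(OC)c2OCc2ccccc2)c1OCc1ccccc1
A6 | alternative 3 | (2E,2'E)-3,3'-{oxybis[3-(benzyloxy)-2-methoxy-4,1-phenylene]}bis{1-[4-(benzyloxy)-2-hydroxyphenyl]prop-2-en-1-one} | COc1c(/C=C/C(=O)c2ccc(OCc3ccccc3)cc2O)ccc(Oc2ccc(/C=C/C(=O)c3ccc(OCc4ccccc4)cc3O)c(OC)c2OCc2ccccc2)c1OCc1ccccc1
A7 | alternative 3 | 3,3'-{oxybis[3-(benzyloxy)-2-methoxy-4,1-phenylene]}bis[7-(benzyloxy)-4H-chromen-4-one] | COc1c(-c2coc3cc(OCc4ccccc4)ccc3c2=O)ccc(Oc2ccc(-c3coc4cc(OCc5ccccc5)ccc4c3=O)c(OC)c2OCc2ccccc2)c1OCc1ccccc1
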